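**Plan**

1. Retrosynthesis cuts, in this order: the prenyl C–C bond at the quaternary carbon C6 (chromene numbering; made as allyl by dearomative allylation, then cross‑metathesis), the acyl–oxygen bond of a temporary lactone between the acid and the C7 oxygen, the C4–C4a acyl bond of the pyranone (ring B), and finally the carbocycle (ring A) itself.
2. Ring A (C4a, C5, C6, C7, C8, C8a) is a masked phloroglucinol: oxygen on C5, C7 and C8a alternates with carbon substituents on C4a, C6 and C8. This alternation lets it be cut into a 3‑alkoxycyclobutenone (C7 carbonyl, C8, C8a–O, C4a) and a siloxyalkyne (C6, C5–O), i.e. a four‑membered ring expanded by two carbons.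
3. Forward: three fragments are made (a siloxyalkyne from (−)‑α‑pinene, all ten terpene carbons kept, pinene C3 becoming C5 of ring A; a chiral alkoxyacetylene; a 3‑phenylglutarate half‑ester). A ketene [2+2] gives the cyclobutenone, the benzannulation gives ring A with all six substituents in place, then ring B, dearomatization at C6, prenyl, lactone opening.
4. Stereochemistry: cyclobutane centres from α‑pinene; the cis‑2,3‑dimethyl centres from an auxiliary‑controlled syn aldol, brought in through an ether C–O bond that is never broken; the benzylic centre from catalytic desymmetrization of the anhydride; the quaternary centre from ligand‑controlled palladium allylation.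

Key step: step 11

Remark: the target is a vinylogous acid and is written in the tautomer of the given structure; the sense of induction of the cinchona catalyst (step 9) and of the diphosphine (step 16) is taken from the usual models and is confirmed on first use, the pseudoenantiomeric catalyst or antipodal ligand serving otherwise without change to the route.

**Step 1**
Reactants: 1 (1S,5S)-(−)-α-pinene
Product: 2 cis-pinonic acid = 2-[(1R,3R)-3-acetyl-2,2-dimethylcyclobutyl]acetic acid
Conditions: RuCl3·xH2O (2 mol%), NaIO4 (4.1 equiv), CCl4/MeCN/H2O (2:2:3), 20 °C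
Reagents that add atoms: sodium periodate [Na+].[O-]I(=O)(=O)=O; water O
Why: RuO4 formed in the flask cleaves the trisubstituted alkene to methyl ketone and carboxylic acid (oxidative alkene cleavage) under non‑basic conditions, so the cis‑1,3‑disubstituted cyclobutane and both terpene stereocentres are kept.

**Step 2**
Reactants: 2 cis-pinonic acid
Product: 3 methyl 2-[(1R,3R)-3-acetyl-2,2-dimethylcyclobutyl]acetate
Conditions: Me3SiCHN2, MeOH/toluene (1:4), 0 °C
Reagents that add atoms: (trimethylsilyl)diazomethane C[Si](C)(C)C=[N+]=[N-]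
Why: O‑methylation of the acid by the diazoalkane is neutral, so the epimerizable ring carbon next to the acetyl group should keep its cis configuration (esterification).

**Step 3**
Reactants: 3 methyl cis-pinonate
Product: 4 methyl 2-[(1R,3S)-2,2-dimethyl-3-(prop-1-en-2-yl)cyclobutyl]acetate
Conditions: Zn, CH2Br2, TiCl4, THF (reagent aged at 5 °C); then 3, CH2Cl2, 20 °C
Reagents that add atoms: dibromomethane BrCBr
Why: Lombardo–Takai methylenation is non‑basic and selective for ketone over ester, so the isopropenyl group should form without epimerization of the adjacent ring carbon.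

**Step 4**
Reactants: 4 methyl 2-[(1R,3S)-2,2-dimethyl-3-(prop-1-en-2-yl)cyclobutyl]acetate
Product: 6 triisopropyl({3-[(1R,3S)-2,2-dimethyl-3-(prop-1-en-2-yl)cyclobutyl]prop-1-yn-1-yl}oxy)silane, via lithium ynolate 5 (not isolated)
Conditions: CH2Br2, lithium 2,2,6,6-tetramethylpiperidide, THF, −78 °C; 4; then LiN(SiMe3)2; then n-BuLi, −78 → 20 °C; then i-Pr3SiCl, −78 → 0 °C
Reagents that add atoms: dibromomethane BrCBr; chlorotriisopropylsilane CC(C)[Si](Cl)(C(C)C)C(C)C
Why: Kowalski ynolate rearrangement: dibromomethyllithium adds to the ester, enolization and bromine–lithium exchange trigger a 1,2‑shift of the alkyl group to the ynolate, and the bulky silyl chloride traps it on oxygen, so the former ester carbon becomes the oxygen‑bearing alkyne carbon.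

**Step 5**
Reactants: 7 (4S)-4-benzyl-3-propanoyl-1,3-oxazolidin-2-one
Product: 9 (4S)-4-benzyl-3-[(2S,3R)-3-hydroxy-2-methylbutanoyl]-1,3-oxazolidin-2-one, via boron enolate 8 (not isolated)
Conditions: n-Bu2BOTf, i-Pr2NEt, CH2Cl2, 0 °C; MeCHO, −78 → 0 °C; then pH 7 buffer, MeOH, H2O2 (30%), 0 °C
Reagents that add atoms: acetaldehyde CC=O
Why: Evans syn aldol reaction: the Z boron enolate reacts through a closed chair transition state on the face away from the benzyl group of the auxiliary, which should set both new centres as (2S,3R) syn.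

**Step 6**
Reactants: 9 (4S)-4-benzyl-3-[(2S,3R)-3-hydroxy-2-methylbutanoyl]-1,3-oxazolidin-2-one
Product: 10 (2R,3R)-2-methylbutane-1,3-diol
Conditions: LiBH4, MeOH (1.1 equiv), THF, 0 °C
Reagents that add atoms: none
Why: Reductive cleavage of the N‑acyl oxazolidinone by borohydride gives the 1,3‑diol without touching either stereocentre and returns the auxiliary.

**Step 7**
Reactants: 10 (2R,3R)-2-methylbutane-1,3-diol
Product: 11 (2R,3R)-3-methyl-4-(trityloxy)butan-2-ol
Conditions: Ph3CCl, Et3N, DMAP (cat.), CH2Cl2, 20 °C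
Reagents that add atoms: trityl chloride ClC(c1ccccc1)(c1ccccc1)c1ccccc1
Why: The bulky trityl chloride etherifies only the primary hydroxyl (selective protection) and gives a group that cannot migrate and is inert to KH and n-BuLi in step 8.

**Step 8**
Reactants: 11 (2R,3R)-3-methyl-4-(trityloxy)butan-2-ol
Product: 14 (2R,3R)-2-(ethynyloxy)-3-methyl-4-(trityloxy)butane, via dichlorovinyl ether 12 (not isolated), via lithium alkoxyacetylide 13 (not isolated)
Conditions: KH, THF, 0 → 20 °C; Cl2C=CHCl; then n-BuLi (2.5 equiv), −78 → −40 °C; MeOH, −78 °C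
Reagents that add atoms: trichloroethylene ClC=C(Cl)Cl
Why: The alkoxide adds to dichloroacetylene formed in the flask, and elimination followed by chlorine–lithium exchange with n-BuLi gives the alkoxyacetylide, which is protonated (dichlorovinyl ether route to alkynyl ethers); the carbinol C–O bond is never broken, so its configuration is retained.

**Step 9**
Reactants: 15 3-phenylglutaric anhydride
Product: 16 (3S)-5-methoxy-5-oxo-3-phenylpentanoic acid
Conditions: MeOH (10 equiv), quinidine-derived bifunctional thiourea catalyst (9-amino-9-deoxy-epi-quinidine 3,5-bis(trifluoromethyl)phenyl thiourea, 10 mol%), MTBE, −20 °C; recrystallization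
Reagents that add atoms: methanol CO
Why: Catalytic desymmetrizing alcoholysis of the prochiral anhydride: the bifunctional cinchona catalyst directs methanol to one of the two enantiotopic carbonyl groups, which should set the benzylic centre as S.

**Step 10**
Reactants: 16 (3S)-5-methoxy-5-oxo-3-phenylpentanoic acid (1.5 equiv); 14 (2R,3R)-2-(ethynyloxy)-3-methyl-4-(trityloxy)butane
Product: 19 methyl (3R)-3-(2-{[(2R,3R)-3-methyl-4-(trityloxy)butan-2-yl]oxy}-4-oxocyclobut-2-en-1-yl)-3-phenylpropanoate (both epimers at the ring CH), via acid chloride 17 (not isolated), via ketene 18 (not isolated)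
Conditions: (COCl)2, DMF (cat.), CH2Cl2, 20 °C, evaporate; then 14, Et3N (slow addition), MeCN, 20 °C
Reagents that add atoms: none
Why: Dehydrochlorination of the acid chloride gives the monoalkylketene, which should undergo regioselective [2+2] cycloaddition with the electron‑rich alkyne (terminal alkyne carbon to the ketene carbonyl carbon) to the 3‑alkoxycyclobutenone; the ring CH forms as both epimers, which is without consequence because it becomes sp2 in step 11.

**Step 11**
Reactants: 19 cyclobutenone methyl (3R)-3-(2-{[(2R,3R)-3-methyl-4-(trityloxy)butan-2-yl]oxy}-4-oxocyclobut-2-en-1-yl)-3-phenylpropanoate; 6 siloxyalkyne triisopropyl({3-[(1R,3S)-2,2-dimethyl-3-(prop-1-en-2-yl)cyclobutyl]prop-1-yn-1-yl}oxy)silane (1.5 equiv)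
Product: 25 (4S)-8-{[(1R,3S)-2,2-dimethyl-3-(prop-1-en-2-yl)cyclobutyl]methyl}-5-{[(2R,3R)-3-methyl-4-(trityloxy)butan-2-yl]oxy}-4-phenyl-7-(triisopropylsilyloxy)chroman-2-one, via vinylketene 20 (not isolated), via vinylcyclobutenone 21 (not isolated), via dienylketene 22 (not isolated), via cyclohexadienone 23 (not isolated), via phenol ester 24 (not isolated)
Conditions: toluene (0.2 M), 80 °C, 3 h; then reflux (110 °C) through 4 Å molecular sieves, 12 h
Reagents that add atoms: none
Why: Danheiser benzannulation: 19 should open by thermal conrotatory 4π ring opening of its C1–C4 bond to vinylketene 20, whose ketene C=C adds to siloxyalkyne 6 in a [2+2] cycloaddition to 2‑vinylcyclobutenone 21; a second 4π opening gives dienylketene 22, which closes by disrotatory 6π electrocyclization (ketene carbon to diene terminus) to dienone 23 and tautomerizes to phenol 24. Net, the four carbons of the cyclobutenone are kept and the two alkyne carbons are inserted between its C1 and C2, a ring expansion from four to six atoms, the closest known reaction type being the benzannulation of 3‑oxygenated cyclobutenones with siloxyalkynes to phloroglucinol derivatives. Ring closures: the transient four‑membered ring by ketene–alkyne [2+2] cycloaddition, ring A by 6π electrocyclization, and the lactone (ring C) by 6‑exo‑trig transesterification of the new phenol onto the methyl ester, helped by the two flanking ortho substituents and by removal of methanol. No stereocentre is created: the ring CH of 19 becomes sp2, and the benzylic, ether and cyclobutane centres are untouched because the medium is neutral and none of them is α to a ketene or an enolizable carbonyl. The selectivity needed is regiochemical, and the polarization of the siloxyalkyne secures it: its nucleophilic alkyl‑bearing carbon bonds to the ketene carbonyl carbon, so the silyloxy group ends meta to the new hydroxyl with the cyclobutylmethyl group between them and all six ring positions are fixed in one operation. Outward rotation of the C4 substituent in the first ring opening keeps the benzylic hydrogen away from the ketene, which should suppress a 1,5‑hydrogen shift.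

**Step 12**
Reactants: 25 trityl ether lactone
Product: 26 (4S)-8-{[(1R,3S)-2,2-dimethyl-3-(prop-1-en-2-yl)cyclobutyl]methyl}-5-{[(2R,3R)-4-hydroxy-3-methylbutan-2-yl]oxy}-4-phenyl-7-(triisopropylsilyloxy)chroman-2-one
Conditions: HCO2H/Et2O (1:1), 20 °C, 20 min; aqueous NaHCO3
Reagents that add atoms: none
Why: Acidolysis of the trityl ether through the trityl cation is fast in formic acid, which is too weak to protonate the isopropenyl group or cleave the aryl silyl ether and contains no alcohol that could open the lactone (deprotection).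

**Step 13**
Reactants: 26 primary alcohol
Product: 28 (2S,3R)-3-({(4S)-8-{[(1R,3S)-2,2-dimethyl-3-(prop-1-en-2-yl)cyclobutyl]methyl}-2-oxo-4-phenyl-7-(triisopropylsilyloxy)chroman-5-yl}oxy)-2-methylbutanoic acid, via aldehyde 27 (not isolated)
Conditions: TEMPO (20 mol%), PhI(OAc)2 (2.5 equiv), MeCN/H2O (1:1), 20 °C
Reagents that add atoms: water O
Why: Oxoammonium‑mediated oxidation takes the primary alcohol through the aldehyde hydrate to the acid under weakly acidic conditions, which should avoid β‑elimination of the aryloxy group and epimerization of the α‑centre, and no free phenol is present to be oxidized.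

**Step 14**
Reactants: 28 carboxylic acid
Product: 30 (2R,3S,10S)-6-{[(1R,3S)-2,2-dimethyl-3-(prop-1-en-2-yl)cyclobutyl]methyl}-2,3-dimethyl-10-phenyl-5-(triisopropylsilyloxy)-2,3,9,10-tetrahydro-4H,8H-pyrano[2,3-f]chromene-4,8-dione, via mixed anhydride 29 (not isolated)
Conditions: (CF3CO)2O (1.5 equiv), CH2Cl2, 0 °C
Reagents that add atoms: none
Why: Intramolecular Friedel–Crafts acylation through the mixed trifluoroacetic anhydride: the only free ring position lies ortho to both ether oxygens and should close the six‑membered pyranone (ring B) at 0 °C without a metal Lewis acid, so the cis‑2,3‑dimethyl centres set in step 5 enter ring B unchanged.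

**Step 15**
Reactants: 30 silyl ether
Product: 31 (2R,3S,10S)-6-{[(1R,3S)-2,2-dimethyl-3-(prop-1-en-2-yl)cyclobutyl]methyl}-5-hydroxy-2,3-dimethyl-10-phenyl-2,3,9,10-tetrahydro-4H,8H-pyrano[2,3-f]chromene-4,8-dione
Conditions: Bu4NF, AcOH (1:1, 1.2 equiv), THF, 0 °C
Reagents that add atoms: none
Why: Fluoride cleaves the aryl silyl ether, which the ortho ketone activates, and the acetic acid buffer keeps the medium non‑basic, so the chromanone α‑centre should not epimerize and the lactone stays closed (desilylation).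

**Step 16**
Reactants: 31 ortho-acyl phenol
Product: 32 (2R,3S,6R,10S)-6-allyl-6-{[(1R,3S)-2,2-dimethyl-3-(prop-1-en-2-yl)cyclobutyl]methyl}-2,3-dimethyl-10-phenyl-2,3,9,10-tetrahydro-4H,8H-pyrano[2,3-f]chromene-4,5,8(6H)-trione
Conditions: allyl tert-butyl carbonate (1.5 equiv), Pd2(dba)3·CHCl3 (2.5 mol%, zerovalent palladium), (R,R)-N,N′-bis[2-(diphenylphosphino)benzoyl]cyclohexane-1,2-diamine (7.5 mol%), CH2Cl2, 0 → 20 °C
Reagents that add atoms: allyl tert-butyl carbonate C=CCOC(=O)OC(C)(C)C
Why: Tsuji–Trost allylation in its asymmetric dearomative form: the chelated phenoxide should attack the π‑allyl palladium complex through the ortho carbon that carries the cyclobutylmethyl group (O‑allylation is reversible under zerovalent palladium and the para carbon is blocked by a secondary alkyl group), and the chiral diphosphine pocket selects the face of the planar nucleophile, setting the quaternary centre as R under ligand control because the substrate stereocentres are remote from C6.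

**Step 17**
Reactants: 32 allyl trione
Product: 33 (2R,3S,6R,10S)-6-{[(1R,3S)-2,2-dimethyl-3-(prop-1-en-2-yl)cyclobutyl]methyl}-2,3-dimethyl-6-(3-methylbut-2-en-1-yl)-10-phenyl-2,3,9,10-tetrahydro-4H,8H-pyrano[2,3-f]chromene-4,5,8(6H)-trione
Conditions: 2-methylbut-2-ene/CH2Cl2 (1:2), second-generation Grubbs catalyst (5 mol%), 40 °C
Reagents that add atoms: 2-methylbut-2-ene CC=C(C)C
Why: Olefin cross‑metathesis with a large excess of 2‑methylbut‑2‑ene should convert the monosubstituted allyl alkene into the prenyl group, while the 1,1‑disubstituted isopropenyl alkene and the fully substituted ring alkenes do not react.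

**Step 18**
Reactants: 33 prenyl lactone
Product: 34 (3S)-3-[(2R,3S,6R)-6-{[(1R,3S)-2,2-dimethyl-3-(prop-1-en-2-yl)cyclobutyl]methyl}-4-hydroxy-2,3-dimethyl-6-(3-methylbut-2-en-1-yl)-5,7-dioxo-3,5,6,7-tetrahydro-2H-chromen-8-yl]-3-phenylpropanoic acid
Conditions: LiOH (3 equiv), THF/H2O (3:1), 0 °C; then HCl (0.5 M) to pH 3, 0 °C
Reagents that add atoms: lithium hydroxide [Li+].[OH-]
Why: Hydroxide should open the enol lactone, the most electrophilic carbonyl, at 0 °C (saponification) to the carboxylate and the vinylogous acid anion, whose delocalized charge protects the chromanone α‑centre and the 1,3‑dicarbonyl unit from further attack, and mild acidification gives the target.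

**Compound list**

1 | (1S,5S)-(−)-α-pinene | CC1=CC[C@H]2C[C@@H]1C2(C)C | starting material
2 | cis-pinonic acid = 2-[(1R,3R)-3-acetyl-2,2-dimethylcyclobutyl]acetic acid | CC(=O)[C@@H]1C[C@H](CC(=O)O)C1(C)C | intermediate
3 | methyl 2-[(1R,3R)-3-acetyl-2,2-dimethylcyclobutyl]acetate | CC(=O)[C@@H]1C[C@H](CC(=O)OC)C1(C)C | intermediate
4 | methyl 2-[(1R,3S)-2,2-dimethyl-3-(prop-1-en-2-yl)cyclobutyl]acetate | C=C(C)[C@@H]1C[C@H](CC(=O)OC)C1(C)C | intermediate
5 | lithium 3-[(1R,3S)-2,2-dimethyl-3-(prop-1-en-2-yl)cyclobutyl]prop-1-yn-1-olate (not isolated) | C=C(C)[C@@H]1C[C@H](CC#C[O-])C1(C)C.[Li+] | intermediate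
6 | triisopropyl({3-[(1R,3S)-2,2-dimethyl-3-(prop-1-en-2-yl)cyclobutyl]prop-1-yn-1-yl}oxy)silane | C=C(C)[C@@H]1C[C@H](CC#CO[Si](C(C)C)(C(C)C)C(C)C)C1(C)C | intermediate
7 | (4S)-4-benzyl-3-propanoyl-1,3-oxazolidin-2-one | CCC(=O)N1[C@@H](Cc2ccccc2)COC1=O | starting material
8 | (Z)-di-n-butylboron enolate of 7 (not isolated) | C/C=C(\OB(CCCC)CCCC)N1[C@@H](Cc2ccccc2)COC1=O | intermediate
9 | (4S)-4-benzyl-3-[(2S,3R)-3-hydroxy-2-methylbutanoyl]-1,3-oxazolidin-2-one | O=C([C@@H](C)[C@@H](C)O)N1[C@@H](Cc2ccccc2)COC1=O | intermediate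
10 | (2R,3R)-2-methylbutane-1,3-diol | OC[C@@H](C)[C@@H](C)O | intermediate
11 | (2R,3R)-3-methyl-4-(trityloxy)butan-2-ol | c1ccccc1C(c1ccccc1)(c1ccccc1)OC[C@@H](C)[C@@H](C)O | intermediate
12 | (2R,3R)-2-{[(E)-1,2-dichloroethenyl]oxy}-3-methyl-4-(trityloxy)butane (not isolated) | c1ccccc1C(c1ccccc1)(c1ccccc1)OC[C@@H](C)[C@@H](C)O/C(Cl)=C\Cl | intermediate
13 | lithium 2-{[(2R,3R)-3-methyl-4-(trityloxy)butan-2-yl]oxy}ethyn-1-ide (not isolated) | c1ccccc1C(c1ccccc1)(c1ccccc1)OC[C@@H](C)[C@@H](C)OC#C[Li] | intermediate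
14 | (2R,3R)-2-(ethynyloxy)-3-methyl-4-(trityloxy)butane | c1ccccc1C(c1ccccc1)(c1ccccc1)OC[C@@H](C)[C@@H](C)OC#C | intermediate
15 | 3-phenylglutaric anhydride (4-phenyloxane-2,6-dione) | O=C1CC(c2ccccc2)CC(=O)O1 | starting material
16 | (3S)-5-methoxy-5-oxo-3-phenylpentanoic acid | OC(=O)C[C@@H](CC(=O)OC)c1ccccc1 | intermediate
17 | methyl (3R)-5-chloro-5-oxo-3-phenylpentanoate (not isolated) | ClC(=O)C[C@@H](CC(=O)OC)c1ccccc1 | intermediate
18 | ketene methyl (3R)-5-oxo-3-phenylpent-4-enoate (not isolated) | O=C=C[C@@H](CC(=O)OC)c1ccccc1 | intermediate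
19 | methyl (3R)-3-(2-{[(2R,3R)-3-methyl-4-(trityloxy)butan-2-yl]oxy}-4-oxocyclobut-2-en-1-yl)-3-phenylpropanoate (both epimers at the ring CH) | O=C1C=C(O[C@H](C)[C@H](C)COC(c2ccccc2)(c2ccccc2)c2ccccc2)C1[C@@H](CC(=O)OC)c1ccccc1 | intermediate
20 | vinylketene methyl (3R,4Z)-5-{[(2R,3R)-3-methyl-4-(trityloxy)butan-2-yl]oxy}-7-oxo-3-phenylhepta-4,6-dienoate (not isolated) | O=C=C/C(O[C@H](C)[C@H](C)COC(c1ccccc1)(c1ccccc1)c1ccccc1)=C/[C@@H](CC(=O)OC)c1ccccc1 | intermediate
21 | 2-vinylcyclobutenone from 20 plus 6: 2-(cyclobutylmethyl)-3-(triisopropylsilyloxy)-4-alkenylcyclobut-2-en-1-one (not isolated) | O=C1C(C[C@H]2C[C@@H](C(C)=C)C2(C)C)=C(O[Si](C(C)C)(C(C)C)C(C)C)C1/C(O[C@H](C)[C@H](C)COC(c1ccccc1)(c1ccccc1)c1ccccc1)=C/[C@@H](CC(=O)OC)c1ccccc1 | intermediate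
22 | dienylketene from ring opening of 21 (not isolated) | O=C=C(C[C@H]1C[C@@H](C(C)=C)C1(C)C)/C(O[Si](C(C)C)(C(C)C)C(C)C)=C\C(O[C@H](C)[C@H](C)COC(c1ccccc1)(c1ccccc1)c1ccccc1)=C\[C@@H](CC(=O)OC)c1ccccc1 | intermediate
23 | cyclohexa-2,4-dienone keto tautomer of 24 (not isolated) | O=C1C(C[C@H]2C[C@@H](C(C)=C)C2(C)C)=C(O[Si](C(C)C)(C(C)C)C(C)C)C=C(O[C@H](C)[C@H](C)COC(c2ccccc2)(c2ccccc2)c2ccccc2)C1[C@@H](CC(=O)OC)c1ccccc1 | intermediate
24 | methyl (3S)-3-[3-{[(1R,3S)-2,2-dimethyl-3-(prop-1-en-2-yl)cyclobutyl]methyl}-2-hydroxy-6-{[(2R,3R)-3-methyl-4-(trityloxy)butan-2-yl]oxy}-4-(triisopropylsilyloxy)phenyl]-3-phenylpropanoate (not isolated) | Oc1c(C[C@H]2C[C@@H](C(C)=C)C2(C)C)c(O[Si](C(C)C)(C(C)C)C(C)C)cc(O[C@H](C)[C@H](C)COC(c2ccccc2)(c2ccccc2)c2ccccc2)c1[C@@H](CC(=O)OC)c1ccccc1 | intermediate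
25 | (4S)-8-{[(1R,3S)-2,2-dimethyl-3-(prop-1-en-2-yl)cyclobutyl]methyl}-5-{[(2R,3R)-3-methyl-4-(trityloxy)butan-2-yl]oxy}-4-phenyl-7-(triisopropylsilyloxy)chroman-2-one | O=C1C[C@@H](c2ccccc2)c2c(O1)c(C[C@H]3C[C@@H](C(C)=C)C3(C)C)c(O[Si](C(C)C)(C(C)C)C(C)C)cc2O[C@H](C)[C@H](C)COC(c2ccccc2)(c2ccccc2)c2ccccc2 | intermediate
26 | (4S)-8-{[(1R,3S)-2,2-dimethyl-3-(prop-1-en-2-yl)cyclobutyl]methyl}-5-{[(2R,3R)-4-hydroxy-3-methylbutan-2-yl]oxy}-4-phenyl-7-(triisopropylsilyloxy)chroman-2-one | O=C1C[C@@H](c2ccccc2)c2c(O1)c(C[C@H]3C[C@@H](C(C)=C)C3(C)C)c(O[Si](C(C)C)(C(C)C)C(C)C)cc2O[C@H](C)[C@H](C)CO | intermediate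
27 | (2S,3R)-3-({(4S)-8-{[(1R,3S)-2,2-dimethyl-3-(prop-1-en-2-yl)cyclobutyl]methyl}-2-oxo-4-phenyl-7-(triisopropylsilyloxy)chroman-5-yl}oxy)-2-methylbutanal (not isolated) | O=C1C[C@@H](c2ccccc2)c2c(O1)c(C[C@H]3C[C@@H](C(C)=C)C3(C)C)c(O[Si](C(C)C)(C(C)C)C(C)C)cc2O[C@H](C)[C@H](C)C=O | intermediate
28 | (2S,3R)-3-({(4S)-8-{[(1R,3S)-2,2-dimethyl-3-(prop-1-en-2-yl)cyclobutyl]methyl}-2-oxo-4-phenyl-7-(triisopropylsilyloxy)chroman-5-yl}oxy)-2-methylbutanoic acid | O=C1C[C@@H](c2ccccc2)c2c(O1)c(C[C@H]3C[C@@H](C(C)=C)C3(C)C)c(O[Si](C(C)C)(C(C)C)C(C)C)cc2O[C@H](C)[C@H](C)C(=O)O | intermediate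
29 | mixed anhydride of 28 and trifluoroacetic acid (not isolated) | O=C1C[C@@H](c2ccccc2)c2c(O1)c(C[C@H]3C[C@@H](C(C)=C)C3(C)C)c(O[Si](C(C)C)(C(C)C)C(C)C)cc2O[C@H](C)[C@H](C)C(=O)OC(=O)C(F)(F)F | intermediate
30 | (2R,3S,10S)-6-{[(1R,3S)-2,2-dimethyl-3-(prop-1-en-2-yl)cyclobutyl]methyl}-2,3-dimethyl-10-phenyl-5-(triisopropylsilyloxy)-2,3,9,10-tetrahydro-4H,8H-pyrano[2,3-f]chromene-4,8-dione | O=C1C[C@@H](c2ccccc2)c2c(O1)c(C[C@H]3C[C@@H](C(C)=C)C3(C)C)c(O[Si](C(C)C)(C(C)C)C(C)C)c3c2O[C@H](C)[C@H](C)C3=O | intermediate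
31 | (2R,3S,10S)-6-{[(1R,3S)-2,2-dimethyl-3-(prop-1-en-2-yl)cyclobutyl]methyl}-5-hydroxy-2,3-dimethyl-10-phenyl-2,3,9,10-tetrahydro-4H,8H-pyrano[2,3-f]chromene-4,8-dione | O=C1C[C@@H](c2ccccc2)c2c(O1)c(C[C@H]3C[C@@H](C(C)=C)C3(C)C)c(O)c3c2O[C@H](C)[C@H](C)C3=O | intermediate
32 | (2R,3S,6R,10S)-6-allyl-6-{[(1R,3S)-2,2-dimethyl-3-(prop-1-en-2-yl)cyclobutyl]methyl}-2,3-dimethyl-10-phenyl-2,3,9,10-tetrahydro-4H,8H-pyrano[2,3-f]chromene-4,5,8(6H)-trione | C=C(C)[C@@H]1C[C@H](C[C@@]2(CC=C)C(=O)C3=C(O[C@H](C)[C@H](C)C3=O)C4=C2OC(=O)C[C@H]4c2ccccc2)C1(C)C | intermediate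
33 | (2R,3S,6R,10S)-6-{[(1R,3S)-2,2-dimethyl-3-(prop-1-en-2-yl)cyclobutyl]methyl}-2,3-dimethyl-6-(3-methylbut-2-en-1-yl)-10-phenyl-2,3,9,10-tetrahydro-4H,8H-pyrano[2,3-f]chromene-4,5,8(6H)-trione | C=C(C)[C@@H]1C[C@H](C[C@@]2(CC=C(C)C)C(=O)C3=C(O[C@H](C)[C@H](C)C3=O)C4=C2OC(=O)C[C@H]4c2ccccc2)C1(C)C | intermediate
34 | (3S)-3-[(2R,3S,6R)-6-{[(1R,3S)-2,2-dimethyl-3-(prop-1-en-2-yl)cyclobutyl]methyl}-4-hydroxy-2,3-dimethyl-6-(3-methylbut-2-en-1-yl)-5,7-dioxo-3,5,6,7-tetrahydro-2H-chromen-8-yl]-3-phenylpropanoic acid | C=C(C)[C@@H]1C[C@H](C[C@@]2(CC=C(C)C)C(=O)C3=C(O)[C@@H](C)[C@@H](C)OC3=C([C@@H](CC(=O)O)c3ccccc3)C2=O)C1(C)C | target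

**Step count and risks**

Total step count: 18. Longest linear sequence: 13 steps (from 7 through steps 5–8 and 10–18).

Steps most likely to fail:

Step 16. The ligand pocket may discriminate the two faces of the phenoxide poorly, so that the quaternary centre forms with low selectivity, or allylation on oxygen may outrun allylation on carbon. The fallback sets out from 31 and gives up catalyst control. The lithium phenoxide (LiN(SiMe3)2, toluene, 0 °C), a tight chelate with the ortho ketone in a non‑polar solvent, is alkylated on carbon with allyl bromide in the classical alkylative dearomatization of acylphloroglucinols. This should give 32 together with its C6 epimer (2R,3S,6S,10S)-6-allyl trione F1; the two are diastereomers and are separated by chromatography. The route is rejoined at 32.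

Step 11. At 80–110 °C the cyclobutenone or the ketenes may be lost by dimerization or by capture with the newly formed phenol before the cycloaddition, and the lactone closure may stay incomplete. The fallback sets out from 19 and 6 and separates the events. Irradiation at 350 nm in CH2Cl2 at 20 °C opens the cyclobutenone photochemically, so the vinylketene 20 is formed and trapped at ambient temperature. The cycloadduct 21 is isolated. Pure 21 is then heated briefly in toluene at 110 °C for the second ring opening and the electrocyclization to 24. Continued reflux through molecular sieves, with a catalytic amount of pyridinium p‑toluenesulfonate if needed, closes the lactone. The route is rejoined at 25. No compound outside the list is made (F0).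

Step 14. Trifluoroacetic acid set free during the acylation may protonate the isopropenyl group, with ring enlargement of the cyclobutane, or the centre next to the new ketone may epimerize. The fallback sets out from 26 and avoids acylium chemistry. Dess–Martin periodinane buffered with NaHCO3 gives the aldehyde 27, here isolated. MgBr2·OEt2 in CH2Cl2 at −40 °C then promotes chelation‑assisted addition of the electron‑rich arene to the aldehyde (intramolecular hydroxyalkylation) to the chroman‑4‑ol F2. A second Dess–Martin oxidation gives the ketone, and the route is rejoined at 30.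

**Further compounds**

F1 | step 16 | (2R,3S,6S,10S)-6-allyl-6-{[(1R,3S)-2,2-dimethyl-3-(prop-1-en-2-yl)cyclobutyl]methyl}-2,3-dimethyl-10-phenyl-2,3,9,10-tetrahydro-4H,8H-pyrano[2,3-f]chromene-4,5,8(6H)-trione | C=C(C)[C@@H]1C[C@H](C[C@]2(CC=C)C(=O)C3=C(O[C@H](C)[C@H](C)C3=O)C4=C2OC(=O)C[C@H]4c2ccccc2)C1(C)C
F0 | step 11 | none | none
F2 | step 14 | (2R,3R,10S)-6-{[(1R,3S)-2,2-dimethyl-3-(prop-1-en-2-yl)cyclobutyl]methyl}-4-hydroxy-2,3-dimethyl-10-phenyl-5-(triisopropylsilyloxy)-3,4,9,10-tetrahydro-2H,8H-pyrano[2,3-f]chromen-8-one (both C4 epimers) | O=C1C[C@@H](c2ccccc2)c2c(O1)c(C[C@H]3C[C@@H](C(C)=C)C3(C)C)c(O[Si](C(C)C)(C(C)C)C(C)C)c3c2O[C@H](C)[C@H](C)C3O
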